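## Retrosynthetic overview

1. Andrographolide 20 is cut at C12=C13 (E-selective cross metathesis) into the 9-allyl decalin diol 15 and (S)-tulipalin B 19. The lactone ring and C14 come ready-made from (S)-3-hydroxy-γ-butyrolactone 16.
2. Diol 15 comes from the acyclic epoxy alcohol 14 in one cascade. Ring A closes first (C4–C5), then ring B (C9–C10), and the allylsilane delivers only the C8=C17 methylene.
3. Key disconnection: the oxirane C–O bonds of 14 (C19–O and C4–O). Ti/tartrate oxygen transfer onto racemic allylic alcohol 13 resolves C3 and creates quaternary C4. The transferred oxygen ends up as 19-OH.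
4. Alcohol 13 comes from bromodienoate 3 by two rounds of ester → DIBAL-H/isopropenyl-MgBr, linked by one Johnson–Claisen rearrangement, followed by a Kumada silylmethylation.
5. Ester 3 comes from ethyl pent-4-ynoate and allyl bromide; the bromoallylation fixes the C8=C9 geometry.

Assumption: a one-flask sequence without isolation of the intermediate counts as one step, and the organometallic solutions 4 and 12 are bought.

## Route

Step 1
Reactants: 1 ethyl pent-4-ynoate; 2 allyl bromide
Product: 3 ethyl (4Z)-4-bromoocta-4,7-dienoate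
Conditions: PdBr2(PhCN)2 (3 mol %), 2 (8 equiv), DME, 0 °C to rt, slow addition of 1
Reagents that add atoms: none
Why: Pd(II)-catalysed bromoallylation of a terminal alkyne: syn-bromopalladation puts Br on the internal carbon, insertion of allyl bromide and β-bromide elimination return PdBr2, so Br and allyl are cis and the ester chain (later C7) is trans to the allyl CH2 (later C11), which later makes C11 equatorial at C9.

Step 2
Reactants: 3 ethyl (4Z)-4-bromoocta-4,7-dienoate; 4 isopropenylmagnesium bromide
Product: 6 rac-(6Z)-6-bromo-2-methyldeca-1,6,9-trien-3-ol, via bromodienal 5 (not isolated)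
Conditions: DIBAL-H (1.05 equiv), CH2Cl2, −78 °C, 1 h; then 4 (2 equiv, THF), −78 to 0 °C; aq. Rochelle salt
Reagents that add atoms: none
Why: One-pot ester semi-reduction and Grignard 1,2-addition: the aluminium hemiacetal is stable at −78 °C and releases aldehyde 5 only on warming, where 4 traps it; the alkenyl bromide and the alkenes are inert, and the racemic carbinol centre is erased in step 3.

Step 3
Reactants: 6 rac-(6Z)-6-bromo-2-methyldeca-1,6,9-trien-3-ol; 7 triethyl orthoacetate
Product: 9 ethyl (4E,8Z)-8-bromo-4-methyldodeca-4,8,11-trienoate, via ketene acetal 8 (not isolated)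
Conditions: 7 (8 equiv), EtCO2H (5 mol %), 138 °C, EtOH distilled off, 3 h
Reagents that add atoms: none
Why: Johnson orthoester Claisen rearrangement: the chair transition state with the carbinol side chain equatorial gives the E-trisubstituted alkene (>97:3), the future C5=C10 bond that dictates the trans ring fusion.

Step 4
Reactants: 9 ethyl (4E,8Z)-8-bromo-4-methyldodeca-4,8,11-trienoate; 4 isopropenylmagnesium bromide
Product: 11 rac-(6E,10Z)-10-bromo-2,6-dimethyltetradeca-1,6,10,13-tetraen-3-ol, via bromotrienal 10 (not isolated)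
Conditions: DIBAL-H (1.05 equiv), CH2Cl2, −78 °C, 1 h; then 4 (2 equiv, THF), −78 to 0 °C; aq. Rochelle salt
Reagents that add atoms: none
Why: Same one-pot semi-reduction and Grignard 1,2-addition as in step 2; the new carbinol centre (future C3) is racemic here and is resolved in step 6.

Step 5
Reactants: 11 rac-(6E,10Z)-10-bromo-2,6-dimethyltetradeca-1,6,10,13-tetraen-3-ol; 12 (trimethylsilyl)methylmagnesium chloride
Product: 13 rac-(6E,10Z)-2,6-dimethyl-10-[(trimethylsilyl)methyl]tetradeca-1,6,10,13-tetraen-3-ol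
Conditions: 12 (3 equiv, Et2O), Pd(PPh3)4 (5 mol %), THF, 55 °C
Reagents that add atoms: none
Why: Kumada–Corriu coupling of an alkenyl bromide with retention of geometry; the reagent has no β-hydrogen, one equivalent is consumed by the OH, and Pd rather than Ni is used so that the allylic alkoxide is not substituted; the acid-sensitive allylsilane is installed only after the hot Claisen step.

Step 6
Reactants: 13 rac-(6E,10Z)-2,6-dimethyl-10-[(trimethylsilyl)methyl]tetradeca-1,6,10,13-tetraen-3-ol
Product: 14 (1R,4E,8Z)-4-methyl-1-[(2S)-2-methyloxiran-2-yl]-8-[(trimethylsilyl)methyl]dodeca-4,8,11-trien-1-ol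
Conditions: Ti(OiPr)4 (10 mol %), D-(−)-DIPT (13 mol %), TBHP (0.45 equiv, decane), 4 Å MS, CH2Cl2, −20 °C; citric acid work-up (no NaOH, to avoid Payne rearrangement); chromatography
Reagents that add atoms: tert-butyl hydroperoxide CC(C)(C)OO
Why: Sharpless kinetic-resolution epoxidation, the key C–O bond formation: with D-(−)-DIPT only the (R)-alcohol reacts fast (k_rel about 100 for 2-methylalk-1-en-3-ols) and gives the erythro (anti) epoxy alcohol, which fixes C3 as R, creates quaternary C4 as S and installs the oxygen that becomes 19-OH, while the isolated alkenes and the allylsilane are not touched by Ti/TBHP.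

Step 7
Reactants: 14 (1R,4E,8Z)-4-methyl-1-[(2S)-2-methyloxiran-2-yl]-8-[(trimethylsilyl)methyl]dodeca-4,8,11-trien-1-ol
Product: 15 (1R,2R,4aS,5R,8aS)-5-allyl-1-(hydroxymethyl)-1,4a-dimethyl-6-methylidenedecahydronaphthalen-2-ol
Conditions: MeAlCl2 (2.2 equiv, hexanes), CH2Cl2 (2 mM), −78 °C, 30 min; aq. Rochelle salt
Reagents that add atoms: none
Why: Proposed new method: chelate-directed 6-exo epoxide-opening cation–olefin bicyclisation of an unprotected α-hydroxy 2,2-disubstituted oxirane, in which the first MeAlCl2 protonolyses O3–H (CH4) to a Cl2Al alkoxide whose Al binds the oxirane oxygen in a five-membered chelate that is only possible in the chair–chair array with O3 equatorial and C19 axial, so C5=C10 attacks C4 anti to the leaving oxygen (inversion, the C19H2–O–Al arm becomes the axial CH2OH), the E-alkene gives the trans fusion (H5 anti to C20), and the Z-allylsilane closes ring B with C11 equatorial and loses Me3Si+ to give only the C8=C17 methylene; the chelated rotamer also has no C3–H or C3–C bond anti to C4–O, which disfavours semipinacol shifts; the closest known reaction types are MeAlCl2- or SnCl4-promoted 6-endo cyclisation of trisubstituted epoxy-polyene allylsilanes and chelation-controlled opening of epoxy alcohols.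

Step 8
Reactants: 16 (S)-3-hydroxy-γ-butyrolactone [(4S)-4-hydroxyoxolan-2-one]
Product: 19 (S)-tulipalin B [(4S)-4-hydroxy-3-methylideneoxolan-2-one], via Mannich base 17 (not isolated), via methiodide 18 (not isolated)
Conditions: LDA (2.3 equiv), THF, −78 °C; Me2N=CH2+ I− (1.3 equiv), −78 to 0 °C; H2O; crude: MeI (5 equiv), MeOH, rt; then aq. NaHCO3/CH2Cl2, rt
Reagents that add atoms: Eschenmoser's salt C=[N+](C)C.[I-]; iodomethane CI (its methyl stays only in intermediate 18)
Why: The dianion of the β-hydroxy lactone is aminomethylated at Cα anti to the alkoxide (Mannich reaction), and quaternisation followed by E1cB loss of NMe3 (α-methylenation) outruns loss of the poor leaving group OH; C14 (S) is carried unchanged from the chiral pool.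

Step 9
Reactants: 15 (1R,2R,4aS,5R,8aS)-5-allyl-1-(hydroxymethyl)-1,4a-dimethyl-6-methylidenedecahydronaphthalen-2-ol; 19 (S)-tulipalin B
Product: 20 andrographolide
Conditions: Hoveyda–Grubbs II (7.5 mol %), 19 (3 equiv), 2,6-dichloro-1,4-benzoquinone (15 mol %), CH2Cl2–THF 4:1, 40 °C, 16 h
Reagents that add atoms: none
Why: Olefin cross metathesis of a terminal alkene with an α-methylene-γ-butyrolactone gives the more stable E-alkylidene lactone (C11 trans to C16); the hindered C8=C17 methylene is inert, the free hydroxyls are tolerated, the benzoquinone suppresses Ru–H isomerisation, and no stereocentre is touched.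

## Compound list

1 | ethyl pent-4-ynoate | C#CCCC(=O)OCC | starting material
2 | allyl bromide | C=CCBr | starting material
3 | ethyl (4Z)-4-bromoocta-4,7-dienoate | CCOC(=O)CC/C(Br)=C/CC=C | intermediate
4 | isopropenylmagnesium bromide | C=C(C)[Mg]Br | starting material
5 | (4Z)-4-bromoocta-4,7-dienal (not isolated) | O=CCC/C(Br)=C/CC=C | intermediate
6 | rac-(6Z)-6-bromo-2-methyldeca-1,6,9-trien-3-ol | C=C(C)C(O)CC/C(Br)=C/CC=C | intermediate
7 | triethyl orthoacetate | CC(OCC)(OCC)OCC | starting material
8 | mixed ketene acetal of 6 (1-ethoxyvinyl ether, not isolated) | C=C(OCC)OC(CC/C(Br)=C/CC=C)C(C)=C | intermediate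
9 | ethyl (4E,8Z)-8-bromo-4-methyldodeca-4,8,11-trienoate | CCOC(=O)CC/C(C)=C/CC/C(Br)=C/CC=C | intermediate
10 | (4E,8Z)-8-bromo-4-methyldodeca-4,8,11-trienal (not isolated) | O=CCC/C(C)=C/CC/C(Br)=C/CC=C | intermediate
11 | rac-(6E,10Z)-10-bromo-2,6-dimethyltetradeca-1,6,10,13-tetraen-3-ol | C=C(C)C(O)CC/C(C)=C/CC/C(Br)=C/CC=C | intermediate
12 | (trimethylsilyl)methylmagnesium chloride | C[Si](C)(C)C[Mg]Cl | starting material
13 | rac-(6E,10Z)-2,6-dimethyl-10-[(trimethylsilyl)methyl]tetradeca-1,6,10,13-tetraen-3-ol | C=C(C)C(O)CC/C(C)=C/CC/C(C[Si](C)(C)C)=C/CC=C | intermediate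
14 | (1R,4E,8Z)-4-methyl-1-[(2S)-2-methyloxiran-2-yl]-8-[(trimethylsilyl)methyl]dodeca-4,8,11-trien-1-ol (erythro epoxy alcohol) | C[C@]1(CO1)[C@H](O)CC/C(C)=C/CC/C(C[Si](C)(C)C)=C/CC=C | intermediate
15 | (1R,2R,4aS,5R,8aS)-5-allyl-1-(hydroxymethyl)-1,4a-dimethyl-6-methylidenedecahydronaphthalen-2-ol (trans-decalin; 3-OH equatorial, CH2OH axial and cis to the angular methyl, allyl equatorial) | C=C1CC[C@@H]2[C@](C)(CO)[C@H](O)CC[C@@]2(C)[C@@H]1CC=C | intermediate
16 | (S)-3-hydroxy-γ-butyrolactone | O=C1C[C@H](O)CO1 | starting material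
17 | trans-(3S,4S)-3-[(dimethylamino)methyl]-4-hydroxyoxolan-2-one (not isolated) | CN(C)C[C@@H]1C(=O)OC[C@H]1O | intermediate
18 | methiodide of 17 (not isolated) | C[N+](C)(C)C[C@@H]1C(=O)OC[C@H]1O.[I-] | intermediate
19 | (S)-tulipalin B, (4S)-4-hydroxy-3-methylideneoxolan-2-one | C=C1C(=O)OC[C@H]1O | intermediate
20 | andrographolide | C=C1CC[C@@H]2[C@](C)(CO)[C@H](O)CC[C@@]2(C)[C@@H]1C/C=C1/C(=O)OC[C@H]1O | target

## Step count

Total step count: 9.
Longest linear sequence: 8 (steps 1–7 and 9).

## The three steps most likely to fail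

**Step 7 (the new step).** The risks are a Meinwald-type hydride shift of the 2,2-disubstituted oxirane to an aldehyde, capture of the C10 cation by the C19 oxygen, and chloride opening of the epoxide. The fallback uses the established 6-endo cyclisation of a Z-derived trisubstituted epoxide, in which the Z substituent ends up axial. It sets out from ester 9 and comes back at 15. DIBAL-H at −78 °C is followed this time by isolation of aldehyde 10. Still–Gennari olefination (ethyl 2-[bis(2,2,2-trifluoroethoxy)phosphoryl]propanoate, KHMDS, 18-crown-6, THF, −78 °C) gives ethyl (2Z,6E,10Z)-10-bromo-2,6-dimethyltetradeca-2,6,10,13-tetraenoate F1. DIBAL-H gives (2Z,6E,10Z)-10-bromo-2,6-dimethyltetradeca-2,6,10,13-tetraen-1-ol F2. Kumada coupling with 12 under Pd(PPh3)4 gives (2Z,6E,10Z)-2,6-dimethyl-10-[(trimethylsilyl)methyl]tetradeca-2,6,10,13-tetraen-1-ol F3. Sharpless epoxidation with L-(+)-DET, which needs no resolution, gives the (2S,3R)-2,3-epoxy alcohol F4. TBSCl and imidazole give its silyl ether F5. SnCl4 in CH2Cl2 at −78 °C closes both rings to the 19-O-TBS ether of the diol F6, and TBAF releases 15.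

**Step 9.** The risks are low conversion of the hindered allyl group with a 1,1-disubstituted partner, E/Z mixtures, and isomerisation of 19. The fallback replaces metathesis by aldol condensation. It sets out from 15 (and 16) and comes back at 20. 2,2-Dimethoxypropane with PPTS gives the 3,19-acetonide F7. OsO4 (cat.)/NaIO4/2,6-lutidine cleaves the unhindered monosubstituted alkene in preference to the congested C8=C17 methylene and gives the C12 aldehyde F8. Lactone 16 is silylated (TBSCl, imidazole) to (S)-4-(tert-butyldimethylsilyloxy)oxolan-2-one F9. Its lithium enolate (LDA, −78 °C) adds to F8 and gives the aldol adduct F10, a mixture of C12 epimers with C13 trans to OTBS. MsCl and Et3N give the C12 mesylate F11, and DBU eliminates it to 3,19-O-isopropylidene-14-O-TBS-andrographolide F12 as the E isomer. Aqueous HF in MeCN removes both protecting groups and gives 20.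

**Step 6.** The risks are the 50 % ceiling of a resolution and Ti-mediated opening of the sensitive 2,2-disubstituted epoxy alcohol. The fallback separates the two tasks into an enantioselective reduction and a substrate-directed epoxidation. It sets out from 13 and comes back at 14. MnO2 in CH2Cl2 gives the isopropenyl ketone F13. (S)-Me-CBS with catecholborane at −78 °C, where the alkenes are not hydroborated and the alkenyl group acts as the large group, gives the (R)-allylic alcohol F14. VO(acac)2/TBHP in toluene at 0 °C then epoxidises under A(1,2)-strain control to the erythro epoxy alcohol 14.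

## Further compounds

F1 | step 7 | ethyl (2Z,6E,10Z)-10-bromo-2,6-dimethyltetradeca-2,6,10,13-tetraenoate | CCOC(=O)/C(C)=C\CC/C(C)=C/CC/C(Br)=C/CC=C
F2 | step 7 | (2Z,6E,10Z)-10-bromo-2,6-dimethyltetradeca-2,6,10,13-tetraen-1-ol | OC/C(C)=C\CC/C(C)=C/CC/C(Br)=C/CC=C
F3 | step 7 | (2Z,6E,10Z)-2,6-dimethyl-10-[(trimethylsilyl)methyl]tetradeca-2,6,10,13-tetraen-1-ol | OC/C(C)=C\CC/C(C)=C/CC/C(C[Si](C)(C)C)=C/CC=C
F4 | step 7 | [(2S,3R)-2-methyl-3-{(3E,7Z)-3-methyl-7-[(trimethylsilyl)methyl]undeca-3,7,10-trienyl}oxiran-2-yl]methanol | C[C@@]1(CO)O[C@@H]1CC/C(C)=C/CC/C(C[Si](C)(C)C)=C/CC=C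
F5 | step 7 | tert-butyldimethylsilyl ether of F4 | C[C@@]1(CO[Si](C)(C)C(C)(C)C)O[C@@H]1CC/C(C)=C/CC/C(C[Si](C)(C)C)=C/CC=C
F6 | step 7 | 19-O-TBS ether of diol 15 | C=C1CC[C@@H]2[C@](C)(CO[Si](C)(C)C(C)(C)C)[C@H](O)CC[C@@]2(C)[C@@H]1CC=C
F7 | step 9 | 3,19-acetonide of diol 15 | C=C1CC[C@@H]2[C@]3(C)COC(C)(C)O[C@@H]3CC[C@@]2(C)[C@@H]1CC=C
F8 | step 9 | C12 aldehyde of the acetonide | C=C1CC[C@@H]2[C@]3(C)COC(C)(C)O[C@@H]3CC[C@@]2(C)[C@@H]1CC=O
F9 | step 9 | (S)-4-(tert-butyldimethylsilyloxy)oxolan-2-one | O=C1C[C@H](O[Si](C)(C)C(C)(C)C)CO1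
F10 | step 9 | aldol adduct of F8 and F9 (C12 epimers) | C=C1CC[C@@H]2[C@]3(C)COC(C)(C)O[C@@H]3CC[C@@]2(C)[C@@H]1CC(O)[C@@H]1C(=O)OC[C@H]1O[Si](C)(C)C(C)(C)C
F11 | step 9 | C12 mesylate of F10 | C=C1CC[C@@H]2[C@]3(C)COC(C)(C)O[C@@H]3CC[C@@]2(C)[C@@H]1CC(OS(C)(=O)=O)[C@@H]1C(=O)OC[C@H]1O[Si](C)(C)C(C)(C)C
F12 | step 9 | 3,19-O-isopropylidene-14-O-TBS-andrographolide | C=C1CC[C@@H]2[C@]3(C)COC(C)(C)O[C@@H]3CC[C@@]2(C)[C@@H]1C/C=C1/C(=O)OC[C@H]1O[Si](C)(C)C(C)(C)C
F13 | step 6 | (6E,10Z)-2,6-dimethyl-10-[(trimethylsilyl)methyl]tetradeca-1,6,10,13-tetraen-3-one | C=C(C)C(=O)CC/C(C)=C/CC/C(C[Si](C)(C)C)=C/CC=C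
F14 | step 6 | (3R,6E,10Z)-2,6-dimethyl-10-[(trimethylsilyl)methyl]tetradeca-1,6,10,13-tetraen-3-ol | C=C(C)[C@H](O)CC/C(C)=C/CC/C(C[Si](C)(C)C)=C/CC=C
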